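Ring A is a hexasubstituted benzene in which oxygen atoms at C2 (OH), C4 (OMe) and C6 (OH) alternate with carbon substituents at C1 (benzoyl), C3 and C5 (prenyl). The plan assembles this ring in one thermal benzannulation. The vinylketene unmasked from racemic 3-methoxy-2,4-diprenylcyclobutenone captures a triisopropylsiloxyalkyne whose propargylic carbon is the benzoyl carbon protected as a dioxolane. The cascade makes the C1–C2, C5–C6 and C2–C3 bonds, closes ring A and delivers the three oxygens already differentiated as free phenol, silyl ether and methyl ether. Each partner is reached in two or three steps from simple acyclic materials, and one final operation unmasks the target.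

Key step: step 6

Remarks on the chemistry:
- Ring A numbering: C1 carries the benzoyl group, C2 and C6 the hydroxyls, C3 and C5 the prenyl groups, C4 the methoxy group. Prenyl = 3-methylbut-2-en-1-yl; TIPS = triisopropylsilyl.
- The target has no stereocentre. The cyclobutenone is used as the racemate (its SMILES shows one enantiomer) and its stereocentre is lost in the key step.
- Outward rotation of the C4 prenyl group places it anti to the ketene carbon across the new double bond. Because methoxy outranks carbon at C3, this vinylketene carries the descriptor Z, not E.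

Step 1
Reactants: 1 trichloroethylene; 2 prenyl bromide (1-bromo-3-methylbut-2-ene)
Product: 5 1-methoxy-5-methylhex-4-en-1-yne, via (E)-1,2-dichloro-1-methoxyethene 3 (not isolated), via lithium methoxyacetylide 4 (not isolated)
Conditions: KH, MeOH, THF, 0 °C; 1, −50 °C → rt; n-BuLi (2.2 equiv), −78 → −40 °C; 2, DMPU, −78 °C → rt
Reagents that add atoms: methanol (CO)
Why: Potassium methoxide should convert 1 by base-induced elimination–addition into dichloroenol ether 3, two equivalents of n-BuLi should turn 3 into acetylide 4 by elimination and chlorine–lithium exchange, and 4 should be alkylated at the primary carbon of 2 in an SN2 reaction promoted by DMPU (one-pot alkynyl ether synthesis of the Greene type).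

Step 2
Reactants: 6 5-methylhex-4-enoic acid
Product: 7 5-methylhex-4-enoyl chloride
Conditions: (COCl)2, DMF (cat.), CH2Cl2, 0 °C → rt
Reagents that add atoms: oxalyl chloride (O=C(Cl)C(=O)Cl)
Why: Vilsmeier-type activation by catalytic DMF should give the acid chloride at a temperature at which the trisubstituted alkene is not hydrochlorinated, the gaseous by-products leaving the solution.

Step 3
Reactants: 7 5-methylhex-4-enoyl chloride; 5 1-methoxy-5-methylhex-4-en-1-yne
Product: 9 rac-3-methoxy-2,4-bis(3-methylbut-2-en-1-yl)cyclobut-2-en-1-one, via prenylketene 8 (not isolated)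
Conditions: Et3N, CH2Cl2, 0 °C → rt, slow addition of 7
Reagents that add atoms: none
Why: Dehydrochlorination of 7 should release aldoketene 8 at low concentration, and the strongly nucleophilic ynol ether 5 should trap it in a regioselective ketene–alkyne (2+2) cycloaddition (prenyl-bearing alkyne carbon to the ketene carbonyl carbon), which places methoxy at C3 and the prenyl groups at C2 and C4; the C4 stereocentre forms without control, which is immaterial because it becomes sp2 in step 6.

Step 4
Reactants: 10 ethyl benzoylformate
Product: 11 ethyl 2-phenyl-1,3-dioxolane-2-carboxylate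
Conditions: TMSOCH2CH2OTMS, TMSOTf (cat.), CH2Cl2, −78 °C → rt
Reagents that add atoms: 1,2-bis(trimethylsilyloxy)ethane (C[Si](C)(C)OCCO[Si](C)(C)C)
Why: Noyori ketalisation should convert the electrophilic ketone carbonyl into the dioxolane under aprotic conditions, so that the ethyl ester is not transesterified by a free diol.

Step 5
Reactants: 11 ethyl 2-phenyl-1,3-dioxolane-2-carboxylate
Product: 14 triisopropyl{[(2-phenyl-1,3-dioxolan-2-yl)ethynyl]oxy}silane, via dibromo enolate 12 (not isolated), via lithium ynolate 13 (not isolated)
Conditions: CH2Br2 (1.1 equiv), LiTMP (lithium 2,2,6,6-tetramethylpiperidide, 2.2 equiv), THF, −78 °C; n-BuLi, −78 °C → rt; TIPSCl, −78 °C → rt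
Reagents that add atoms: dibromomethane (BrCBr); triisopropylsilyl chloride (CC(C)[Si](Cl)(C(C)C)C(C)C)
Why: In this Kowalski ester homologation dibromomethyllithium should add to the non-enolisable ester, the derived dibromo enolate 12 should undergo bromine–lithium exchange and 1,2-migration of the ketal-bearing carbon to give ynolate 13, and the bulky silyl chloride should trap 13 on oxygen.

Step 6
Reactants: 9 rac-3-methoxy-2,4-bis(3-methylbut-2-en-1-yl)cyclobut-2-en-1-one; 14 triisopropyl{[(2-phenyl-1,3-dioxolan-2-yl)ethynyl]oxy}silane
Product: 19 3-methoxy-2,4-bis(3-methylbut-2-en-1-yl)-6-(2-phenyl-1,3-dioxolan-2-yl)-5-(triisopropylsilyloxy)phenol, via vinylketene 15 (not isolated), via vinylcyclobutenone 16 (not isolated), via dienylketene 17 (not isolated), via cyclohexadienone 18 (not isolated)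
Conditions: 14 (1.5 equiv), toluene, 110 → 130 °C, sealed tube, Ar
Reagents that add atoms: none
Why: Thermal conrotatory 4π opening of 9 should give vinylketene 15 with the C4 prenyl group rotated outward, and the ketene C=C of 15 then adds 14 in a (2+2) cycloaddition in which the nucleophilic, ketal-bearing alkyne carbon bonds to the ketene carbonyl carbon (C1–C2) and the silyloxy-bearing carbon to the former C2 of 9 (C5–C6). Vinylcyclobutenone 16 opens reversibly to dienylketene 17, and the isomer with the methoxyvinyl arm cis to the ketene closes ring A by a thermally allowed disrotatory 6π electrocyclisation (six-membered closure, C2–C3); tautomerisation of dienone 18 to phenol 19 makes the sequence irreversible. The closest known reaction type is the Danheiser benzannulation of cyclobutenones with trialkylsiloxyalkynes, here applied to a 3-alkoxycyclobutenone and a more hindered alkyne. No stereocentre is formed, and the one in 9 is erased. The step needs a single orientation in the ketene–alkyne cycloaddition, which the polarisation of the silyl ynol ether secures, and an outward-rotated C4 substituent, which the alkyl nature of the prenyl group secures; the ketal keeps the benzoyl carbon from engaging ketenes as an acyl or ynone unit.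

Step 7
Reactants: 19 3-methoxy-2,4-bis(3-methylbut-2-en-1-yl)-6-(2-phenyl-1,3-dioxolan-2-yl)-5-(triisopropylsilyloxy)phenol
Product: 21 [2,6-dihydroxy-4-methoxy-3,5-bis(3-methylbut-2-en-1-yl)phenyl](phenyl)methanone, via resorcinol ketal 20 (not isolated)
Conditions: Bu4NF (TBAF), THF, 0 °C; then 1 M aq HCl, rt
Reagents that add atoms: water (O)
Why: Fluoride should cleave the aryl silyl ether, and dilute aqueous acid should then hydrolyse the dioxolane, whose ionisation is assisted by the two ortho hydroxyl groups, under conditions too mild to cyclise the ortho-prenyl phenols to chromans.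

Compound list
1 | trichloroethylene | ClC=C(Cl)Cl | starting material
2 | prenyl bromide (1-bromo-3-methylbut-2-ene) | CC(C)=CCBr | starting material
3 | (E)-1,2-dichloro-1-methoxyethene | CO/C(Cl)=C\Cl | intermediate
4 | lithium methoxyacetylide | [Li]C#COC | intermediate
5 | 1-methoxy-5-methylhex-4-en-1-yne | COC#CCC=C(C)C | intermediate
6 | 5-methylhex-4-enoic acid | CC(C)=CCCC(=O)O | starting material
7 | 5-methylhex-4-enoyl chloride | CC(C)=CCCC(=O)Cl | intermediate
8 | prenylketene (5-methylhexa-1,4-dien-1-one) | CC(C)=CCC=C=O | intermediate
9 | rac-3-methoxy-2,4-bis(3-methylbut-2-en-1-yl)cyclobut-2-en-1-one (racemate; one enantiomer written) | COC1=C(CC=C(C)C)C(=O)[C@H]1CC=C(C)C | intermediate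
10 | ethyl benzoylformate (ethyl 2-oxo-2-phenylacetate) | CCOC(=O)C(=O)c1ccccc1 | starting material
11 | ethyl 2-phenyl-1,3-dioxolane-2-carboxylate | CCOC(=O)C1(c2ccccc2)OCCO1 | intermediate
12 | lithium 2,2-dibromo-1-(2-phenyl-1,3-dioxolan-2-yl)ethen-1-olate | [Li]OC(=C(Br)Br)C1(c2ccccc2)OCCO1 | intermediate
13 | lithium 2-(2-phenyl-1,3-dioxolan-2-yl)ethyn-1-olate | [Li]OC#CC1(c2ccccc2)OCCO1 | intermediate
14 | triisopropyl{[(2-phenyl-1,3-dioxolan-2-yl)ethynyl]oxy}silane | CC(C)[Si](OC#CC1(c2ccccc2)OCCO1)(C(C)C)C(C)C | intermediate
15 | (3Z)-3-methoxy-7-methyl-2-(3-methylbut-2-en-1-yl)octa-1,3,6-trien-1-one | O=C=C(CC=C(C)C)/C(OC)=C/CC=C(C)C | intermediate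
16 | 4-[(1Z)-1-methoxy-5-methylhexa-1,4-dien-1-yl]-4-(3-methylbut-2-en-1-yl)-2-(2-phenyl-1,3-dioxolan-2-yl)-3-(triisopropylsilyloxy)cyclobut-2-en-1-one (racemic; configuration left open) | O=C1C(C2(c3ccccc3)OCCO2)=C(O[Si](C(C)C)(C(C)C)C(C)C)C1(CC=C(C)C)/C(OC)=C/CC=C(C)C | intermediate
17 | (3E,5Z)-5-methoxy-9-methyl-4-(3-methylbut-2-en-1-yl)-2-(2-phenyl-1,3-dioxolan-2-yl)-3-(triisopropylsilyloxy)deca-1,3,5,8-tetraen-1-one | O=C=C(C1(c2ccccc2)OCCO1)/C(O[Si](C(C)C)(C(C)C)C(C)C)=C(CC=C(C)C)\C(OC)=C\CC=C(C)C | intermediate
18 | 5-methoxy-4,6-bis(3-methylbut-2-en-1-yl)-2-(2-phenyl-1,3-dioxolan-2-yl)-3-(triisopropylsilyloxy)cyclohexa-2,4-dien-1-one (racemic; configuration left open) | O=C1C(C2(c3ccccc3)OCCO2)=C(O[Si](C(C)C)(C(C)C)C(C)C)C(CC=C(C)C)=C(OC)C1CC=C(C)C | intermediate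
19 | 3-methoxy-2,4-bis(3-methylbut-2-en-1-yl)-6-(2-phenyl-1,3-dioxolan-2-yl)-5-(triisopropylsilyloxy)phenol | COc1c(CC=C(C)C)c(O)c(C2(c3ccccc3)OCCO2)c(O[Si](C(C)C)(C(C)C)C(C)C)c1CC=C(C)C | intermediate
20 | 5-methoxy-4,6-bis(3-methylbut-2-en-1-yl)-2-(2-phenyl-1,3-dioxolan-2-yl)benzene-1,3-diol | COc1c(CC=C(C)C)c(O)c(C2(c3ccccc3)OCCO2)c(O)c1CC=C(C)C | intermediate
21 | [2,6-dihydroxy-4-methoxy-3,5-bis(3-methylbut-2-en-1-yl)phenyl](phenyl)methanone | COc1c(CC=C(C)C)c(O)c(C(=O)c2ccccc2)c(O)c1CC=C(C)C | target

Total step count: 7
Longest linear sequence: 4 steps (steps 4, 5, 6, 7; the branches through step 1 or step 2, then steps 3, 6, 7, are equally long)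

Steps most likely to fail

Step 6 (key step, where the risk of the route is concentrated). The cyclobutenone is stabilised as a vinylogous ester and may open too slowly, so that the siloxyalkyne is lost by thermal silyl migration before it is consumed. The quaternary ketal carbon next to the alkyne may also retard the cycloaddition enough for the vinylketene to acylate the product phenol instead. Opening 9 by irradiation at room temperature would be tried first, but that changes only the conditions. The fallback takes ring A from an intact phloroglucinol instead of assembling it. It sets out from 2 and comes back to the route at 21. Purchased 2,4,6-trihydroxybenzophenone F1 should be methylated selectively at the non-chelated para hydroxyl (dimethyl sulfate, one equivalent, K2CO3, acetone) to give 2,6-dihydroxy-4-methoxybenzophenone F2. F2 would then be C-prenylated twice with 2 (10 % aqueous KOH, 0 °C) at its two free ring carbons. This nuclear prenylation of acylphloroglucinols is a known reaction class; it is expected to be unselective but is short.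

Step 5. The carbenoid derived from 12 may fragment instead of rearranging, because the migrating carbon is quaternary and carries two oxygens. The propargylic ketal of 14 may also ionise on contact with traces of acid during isolation. The fallback makes the ynolate by oxidation of an acetylide instead of by ester homologation. It sets out from 11 and comes back at 13, and so at 14. Reduction of 11 with DIBAL-H at −78 °C should give 2-phenyl-1,3-dioxolane-2-carbaldehyde F3. Seyferth–Gilbert homologation with the Ohira–Bestmann reagent (K2CO3, MeOH) should give 2-ethynyl-2-phenyl-1,3-dioxolane F4. Deprotonation with LiN(SiMe3)2 should give lithium (2-phenyl-1,3-dioxolan-2-yl)ethynide F5, and oxidation of F5 with lithium tert-butyl peroxide (Julia ynolate synthesis) should give 13, which is silylated with TIPSCl as in step 5.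

Step 3. Amine-catalysed dimerisation of the aldoketene may outrun the cycloaddition, and the ammonium chloride may protonate the acid-sensitive ynol ether. The fallback generates the ketene thermally, free of amine and salt, from a tert-butyl ynol ether. It sets out from 1 and 2 and comes back at 8, and so at 9. The one-pot sequence of step 1, run with tert-butanol in place of methanol, should lead through (E)-1-tert-butoxy-1,2-dichloroethene F6 and lithium tert-butoxyacetylide F7 to 1-tert-butoxy-5-methylhex-4-en-1-yne F8. Slow addition of F8 to an excess of 5 in toluene at 60–70 °C should release 8 by retro-ene loss of isobutene, and 5 should trap it to give 9. This temperature is below that at which 9 itself is expected to open.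

Further compounds
F1 | step 6 | 2,4,6-trihydroxybenzophenone (purchased) | O=C(c1ccccc1)c1c(O)cc(O)cc1O
F2 | step 6 | 2,6-dihydroxy-4-methoxybenzophenone | COc1cc(O)c(C(=O)c2ccccc2)c(O)c1
F3 | step 5 | 2-phenyl-1,3-dioxolane-2-carbaldehyde | O=CC1(c2ccccc2)OCCO1
F4 | step 5 | 2-ethynyl-2-phenyl-1,3-dioxolane | C#CC1(c2ccccc2)OCCO1
F5 | step 5 | lithium (2-phenyl-1,3-dioxolan-2-yl)ethynide | [Li]C#CC1(c2ccccc2)OCCO1
F6 | step 3 | (E)-1-tert-butoxy-1,2-dichloroethene | CC(C)(C)O/C(Cl)=C\Cl
F7 | step 3 | lithium tert-butoxyacetylide | [Li]C#COC(C)(C)C
F8 | step 3 | 1-tert-butoxy-5-methylhex-4-en-1-yne | CC(C)=CCC#COC(C)(C)C
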